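**Plan**

- Numbering: coumarin numbering (O1 to C8a) for benzene ring A and pyranone ring B; ring C is the furan, ring D the phenol ring, ring E the dimethyldihydropyran on C5–O and C6. The target has no stereocentre, so nothing has to be controlled.
- Retrosynthesis, in order: the ring D pivalate; the O1–C8a bond of lactone ring B (back to C8a–H and a free CO2H on furan C3); the furan O–C2 bond together with the C3–CO2 bond (carbonylative annulation of an ortho-alkynylphenol); the aryl–alkyne bond; last, ring E.
- Enabling feature: O1 sits on C8a, the ring A carbon ortho to the C4–C4a aryl–furan bond, and the other ortho carbon C5 already bears the ring E oxygen. Ring A therefore needs only two oxygens until the lactone closes, and the acid can reach a single C–H.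
- Forward: ring E is built on the ring A aldehyde (propargyl ether Claisen, hydrogenation), the aldehyde becomes an alkyne, Sonogashira coupling joins ring D, ring C closes with uptake of CO, ring B closes last by anodic C–H acyloxylation, and the pivalate is removed.

Key step: step 10

Remark: compounds 1, 2 and 9 are taken to be commercial.

**Route**

Step 1
Reactants: 1 2-hydroxy-4-methoxybenzaldehyde; 2 3-chloro-3-methylbut-1-yne
Product: 3 4-methoxy-2-[(2-methylbut-3-yn-2-yl)oxy]benzaldehyde
Conditions: DBU, CuCl2·2H2O (cat.), MeCN, 0 °C to rt
Reagents that add atoms: none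
Why: Copper-catalysed propargylic etherification (a Williamson-type O-alkylation through a copper acetylide) should alkylate even this hydrogen-bonded, electron-poor phenol at the tertiary carbon, where a plain SN2 reaction would be too slow.

Step 2
Reactants: 3 4-methoxy-2-[(2-methylbut-3-yn-2-yl)oxy]benzaldehyde
Product: 6 5-methoxy-2,2-dimethyl-2H-chromene-8-carbaldehyde, via allenylphenol 4 (not isolated), via quinone methide 5 (not isolated)
Conditions: PhNEt2, 185 °C
Reagents that add atoms: none
Why: The aryl propargyl ether Claisen rearrangement can only reach benzaldehyde C3, the one free ortho carbon, and the resulting allenylphenol 4 should pass by 1,5-hydrogen shift to quinone methide 5, which closes ring E by oxa-6π electrocyclization.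

Step 3
Reactants: 6 5-methoxy-2,2-dimethyl-2H-chromene-8-carbaldehyde
Product: 7 5-methoxy-2,2-dimethylchroman-8-carbaldehyde
Conditions: H2 (1 atm), 10% Pd/C, Ph2S (cat.), EtOAc, rt
Reagents that add atoms: none
Why: Catalytic hydrogenation over sulfide-moderated palladium should saturate the styrene-type C3=C4 bond of the chromene while leaving the electron-rich aryl aldehyde and the aryl ethers untouched.

Step 4
Reactants: 7 5-methoxy-2,2-dimethylchroman-8-carbaldehyde
Product: 8 8-ethynyl-5-methoxy-2,2-dimethylchroman
Conditions: dimethyl (1-diazo-2-oxopropyl)phosphonate, K2CO3, MeOH, 0 °C to rt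
Reagents that add atoms: dimethyl (1-diazo-2-oxopropyl)phosphonate, COP(=O)(OC)C(=[N+]=[N-])C(C)=O
Why: The Seyferth–Gilbert homologation in its Ohira–Bestmann form (olefination by the deacylated diazophosphonate, loss of N2 and 1,2-hydrogen shift of the alkylidene carbene) converts non-enolisable aryl aldehydes into terminal alkynes under mild base.

Step 5
Reactants: 9 4-iodoresorcinol
Product: 10 4-iodo-1,3-phenylene diacetate
Conditions: Ac2O, pyridine, DMAP (cat.), CH2Cl2, 0 °C to rt
Reagents that add atoms: acetic anhydride, CC(=O)OC(C)=O
Why: DMAP-catalysed acetylation masks both phenols, so that the hydroxyl ortho to iodine cannot add to the alkyne during the cross-coupling and give a benzofuran without the C3 carboxyl carbon.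

Step 6
Reactants: 8 8-ethynyl-5-methoxy-2,2-dimethylchroman; 10 4-iodo-1,3-phenylene diacetate
Product: 11 4-[(5-methoxy-2,2-dimethylchroman-8-yl)ethynyl]-1,3-phenylene diacetate
Conditions: PdCl2(PPh3)2 (cat.), CuI (cat.), Et3N, THF, degassed, rt to 40 °C
Reagents that add atoms: none
Why: In this Sonogashira coupling the aryl iodide adds oxidatively to zerovalent palladium at room temperature, the copper acetylide of 8 transmetalates, and the aryl acetates tolerate triethylamine.

Step 7
Reactants: 11 4-[(5-methoxy-2,2-dimethylchroman-8-yl)ethynyl]-1,3-phenylene diacetate
Product: 13 methyl 6-hydroxy-2-(5-methoxy-2,2-dimethylchroman-8-yl)benzofuran-3-carboxylate, via alkynylresorcinol 12 (not isolated)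
Conditions: Cs2CO3, MeOH, rt; then PdI2 (cat.), thiourea (cat.), CBr4, CO (1 atm), 40 °C
Reagents that add atoms: carbon monoxide, [C-]#[O+]; methanol, CO
Why: After methanolysis of both acetates, divalent palladium activates the alkyne for 5-endo-dig attack of the ortho phenoxide (ring C), the 3-benzofuranylpalladium species inserts CO and is cleaved by methanol, and CBr4 returns zerovalent palladium to the divalent state, which is the known palladium-catalysed carbonylative annulation of ortho-alkynylphenols to benzofuran-3-carboxylates.

Step 8
Reactants: 13 methyl 6-hydroxy-2-(5-methoxy-2,2-dimethylchroman-8-yl)benzofuran-3-carboxylate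
Product: 14 6-hydroxy-2-(5-methoxy-2,2-dimethylchroman-8-yl)benzofuran-3-carboxylic acid
Conditions: NaOH, H2O/MeOH/THF, 60 °C; then 1 M HCl
Reagents that add atoms: sodium hydroxide, [Na+].[OH-]
Why: Saponification of the methyl ester by acyl–oxygen cleavage should proceed on warming, with the phenoxide and the aryl ethers inert to hydroxide and the acid set free on acidification.

Step 9
Reactants: 14 6-hydroxy-2-(5-methoxy-2,2-dimethylchroman-8-yl)benzofuran-3-carboxylic acid
Product: 15 2-(5-methoxy-2,2-dimethylchroman-8-yl)-6-(pivaloyloxy)benzofuran-3-carboxylic acid
Conditions: NaOH (2.2 equiv), H2O/THF, 0 °C, PivCl (1.2 equiv); then 1 M HCl to pH 3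
Reagents that add atoms: pivaloyl chloride, CC(C)(C)C(Cl)=O
Why: Under Schotten–Baumann conditions the phenoxide is a far better nucleophile than the hindered, hydrated carboxylate, so acylation should occur at the ring D oxygen only and the acid is recovered on acidification.

Step 10
Reactants: 15 2-(5-methoxy-2,2-dimethylchroman-8-yl)-6-(pivaloyloxy)benzofuran-3-carboxylic acid
Product: 16 pentacyclic lactone pivalate (the target with its ring D hydroxyl esterified by pivalic acid)
Conditions: undivided cell, graphite anode, platinum cathode, constant current 5 mA cm−2 (about 2.5 F mol−1), nBu4NBF4 (0.1 M), 2,6-lutidine (1 equiv), MeCN/HFIP 4:1, rt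
Reagents that add atoms: none
Why: The carboxylate of 15 (or its arylbenzofuran π system, which the carboxylate then traps) is oxidised at the anode, the acyloxy oxygen bonds to ring A, and loss of a second electron and of the C8a proton restores aromaticity while protons are reduced to H2 at the cathode. The closest known reaction type is the anodic dehydrogenative lactonization of biaryl-2-carboxylic acids to benzocoumarins, of which a 2-arylbenzofuran-3-carboxylic acid is a heteroaryl member and which is known to form the C–O bond meta to an alkoxy group. Ring B closes as a six-membered lactone either by direct 6-endo attack at C8a or by 5-exo ipso attack at C4a followed by a 1,2-acyloxy shift; C4a is ortho to the ring E oxygen and para to the methoxy group, so the spiro route is electronically matched and makes up for C8a being meta to both oxygens. No stereocentre is formed. Site selectivity is needed between the two carbons ortho to the C4–C4a bond and is secured because C5 carries the ring E oxygen and no hydrogen, so only C8a can lose a proton. Chemoselectivity against over-oxidation rests on the electron-poor pivalate on ring D, on the poorly nucleophilic HFIP medium that should leave the ring E benzylic CH2 and the free C8 position untrapped, and on the lactone being harder to oxidise than the carboxylate.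

Step 11
Reactants: 16 pentacyclic lactone pivalate
Product: 17 CNP0304440.0 (target)
Conditions: K2CO3, MeOH/THF, rt; then 1 M HCl
Reagents that add atoms: none
Why: Base-mediated methanolysis (transesterification) of the aryl pivalate frees the ring D phenoxide, and the acidic work-up protonates it and would re-form ring B had methoxide opened the lactone, since the C8a oxygen and the C3 carbonyl are held next to each other.

**Compound list**

1 | 2-hydroxy-4-methoxybenzaldehyde | COc1ccc(C=O)c(O)c1 | starting material
2 | 3-chloro-3-methylbut-1-yne | CC(C)(Cl)C#C | starting material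
3 | 4-methoxy-2-[(2-methylbut-3-yn-2-yl)oxy]benzaldehyde | COc1ccc(C=O)c(OC(C)(C)C#C)c1 | intermediate
4 | 2-hydroxy-4-methoxy-3-(3-methylbuta-1,2-dien-1-yl)benzaldehyde (allenylphenol) | COc1ccc(C=O)c(O)c1C=C=C(C)C | intermediate (not isolated)
5 | 4-methoxy-5-(3-methylbut-2-en-1-ylidene)-6-oxocyclohexa-1,3-diene-1-carbaldehyde (ortho-quinone methide) | COC1=CC=C(C=O)C(=O)C1=CC=C(C)C | intermediate (not isolated)
6 | 5-methoxy-2,2-dimethyl-2H-chromene-8-carbaldehyde | COc1ccc(C=O)c2c1C=CC(C)(C)O2 | intermediate
7 | 5-methoxy-2,2-dimethylchroman-8-carbaldehyde | COc1ccc(C=O)c2c1CCC(C)(C)O2 | intermediate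
8 | 8-ethynyl-5-methoxy-2,2-dimethylchroman | COc1ccc(C#C)c2c1CCC(C)(C)O2 | intermediate
9 | 4-iodoresorcinol (4-iodobenzene-1,3-diol) | Oc1ccc(I)c(O)c1 | starting material
10 | 4-iodo-1,3-phenylene diacetate | CC(=O)Oc1ccc(I)c(OC(C)=O)c1 | intermediate
11 | 4-[(5-methoxy-2,2-dimethylchroman-8-yl)ethynyl]-1,3-phenylene diacetate | COc1ccc(C#Cc3ccc(OC(C)=O)cc3OC(C)=O)c2c1CCC(C)(C)O2 | intermediate
12 | 4-[(5-methoxy-2,2-dimethylchroman-8-yl)ethynyl]benzene-1,3-diol (alkynylresorcinol) | COc1ccc(C#Cc3ccc(O)cc3O)c2c1CCC(C)(C)O2 | intermediate (not isolated)
13 | methyl 6-hydroxy-2-(5-methoxy-2,2-dimethylchroman-8-yl)benzofuran-3-carboxylate | COc1ccc(-c2oc3cc(O)ccc3c2C(=O)OC)c2c1CCC(C)(C)O2 | intermediate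
14 | 6-hydroxy-2-(5-methoxy-2,2-dimethylchroman-8-yl)benzofuran-3-carboxylic acid | COc1ccc(-c2oc3cc(O)ccc3c2C(=O)O)c2c1CCC(C)(C)O2 | intermediate
15 | 2-(5-methoxy-2,2-dimethylchroman-8-yl)-6-(pivaloyloxy)benzofuran-3-carboxylic acid | COc1ccc(-c2oc3cc(OC(=O)C(C)(C)C)ccc3c2C(=O)O)c2c1CCC(C)(C)O2 | intermediate
16 | pentacyclic lactone pivalate: coumestan with methoxy on C7, ring E fused at C5 (oxygen) and C6 (CH2), and pivaloyloxy on ring D para to the carbon joined to furan C3 | COc1cc2oc(=O)c3c4ccc(OC(=O)C(C)(C)C)cc4oc3c2c2c1CCC(C)(C)O2 | intermediate
17 | CNP0304440.0: the same pentacycle with a free ring D hydroxyl | COc1cc2oc(=O)c3c4ccc(O)cc4oc3c2c2c1CCC(C)(C)O2 | target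

**Count**

Total steps: 11. Longest linear sequence: 10 steps (steps 1 to 4 and 6 to 11, from compound 1); step 5 is the one-step side branch from compound 9.

**Steps most likely to fail**

Step 10. The oxidation may be diverted from C8a in three ways: ipso attack of the acyloxy oxygen at C5 with opening of ring E, benzylic oxidation of the ring E CH2 next to ring A, or intermolecular coupling through the free C8 position. The fallback sets out from acid 15 and returns at lactone 16, replacing electron transfer by carboxylate-directed C–H palladation: Pd(OAc)2 (cat.), PhI(OAc)2, KOAc and N-acetylglycine in tBuOH at 80 °C. The carboxylate should deliver divalent palladium to the C8a–H bond, oxidation to tetravalent palladium and C–O reductive elimination then close ring B, and the metalation step does not depend on the oxygen pattern of ring A. No new compound arises (F0).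

Step 7. The 3-benzofuranylpalladium intermediate may be protonated before CO insertion, or the phenoxide may cyclise under base alone; both give ring C without the carboxyl carbon. The free ring D phenoxide may also be halogenated by CBr4. The fallback sets out from diacetate 11 and returns at ester 13, separating ring closure from carbonylation. Methanolysis with K2CO3 in MeOH gives alkynylresorcinol 12, now isolated. Iodocyclisation with I2 and NaHCO3 in MeCN at 0 °C should give 3-iodo-2-(5-methoxy-2,2-dimethylchroman-8-yl)benzofuran-6-ol F1. Non-oxidative methoxycarbonylation of its C–I bond with PdCl2(PPh3)2, CO (1 atm) and Et3N in MeOH/DMF at 70 °C then gives 13.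

Step 1. O-alkylation of the hydrogen-bonded phenol may be slow, so that elimination of HCl from the tertiary chloride to the enyne consumes the reagent. The fallback sets out from aldehyde 1 and returns at chromene 6, bypassing ether 3. Thermal condensation of 1 with 1,1-diethoxy-3-methylbut-2-ene in 3-picoline/p-xylene at 140 °C should exchange the acetal onto the phenol, lose ethanol, alkylate the only free ortho carbon and close ring E by oxa-6π electrocyclization. No new compound arises (F0).

**Further compounds**

F0 | step 10 | none | none
F1 | step 7 | 3-iodo-2-(5-methoxy-2,2-dimethylchroman-8-yl)benzofuran-6-ol | COc1ccc(-c2oc3cc(O)ccc3c2I)c2c1CCC(C)(C)O2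
F0 | step 1 | none | none
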